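Azulene numbering is used (C3 carbinol, C3a fusion CH, C4 ester carbon, C8a quaternary carbon). Everything rests on disconnecting C3–C3a. C3a lies between the C4 oxygen-bearing carbon and quaternary C8a of the seven-membered ring, so it can be a keto carbenoid of a cycloheptenone, and the C3 carbinol C–H, α to oxygen on the C8a side chain, sits 1,5 to it. One rhodium-catalysed C–H insertion closes the five-membered ring, sets the cis fusion and carries the C3 configuration over with retention. The precursor is a 7-diazo-3,6-dimethylcyclohept-2-enone whose quaternary C6 bears a (3R)-4-methyl-3-(triethylsilyloxy)pentyl chain; the small silyl group keeps the final tertiary ether cleavable.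

Key step: step 11

Remarks and assumptions
- The target is (3R,3aS,4R,8aR): the rings are cis-fused, the C3a hydrogen and the C8a methyl lie on one face, and the C3 hydroxyl and the C4 ester oxygen lie on the other.
- Assumption: the sense of induction in step 9 is set by the choice of ligand antipode (both are available from D- or L-leucinol); the antipode that gives 6R is fixed in a small-scale trial.
- The carbinol is carried as a triethylsilyl ether. It is hindered enough to keep the ether oxygen away from the carbenoid, yet it can be removed from the tertiary position with buffered fluoride next to the allylic ester.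
- The symmetric dienone is made from commercial 3-methylcyclohex-2-en-1-one by one-carbon ring expansion.

Step 1
Reactants: 1 3-methylcyclohex-2-en-1-one
Product: 3 3,6-dimethylcyclohex-2-en-1-one (racemic), via lithium dienolate 2 (not isolated)
Conditions: LiN(iPr)2, THF, −78 °C; MeI, −78 → 0 °C
Reagents that add atoms: iodomethane, CI
Why: Kinetic deprotonation of the enone by the lithium amide takes place at the α′ carbon and the cross-conjugated enolate is methylated there (α′-alkylation of an enone); the new stereocentre is racemic and is erased in step 2.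

Step 2
Reactants: 3 3,6-dimethylcyclohex-2-en-1-one
Product: 5 [(2,5-dimethylcyclohexa-1,5-dien-1-yl)oxy]trimethylsilane, via lithium dienolate 4 (not isolated)
Conditions: LiN(iPr)2, THF, −78 °C; Me3SiCl, Et3N, −78 °C → rt
Reagents that add atoms: chlorotrimethylsilane, C[Si](C)(C)Cl
Why: A second kinetic α′-deprotonation followed by O-silylation (silyl enol ether formation) should give the 2-silyloxy-1,3-diene, which has no stereocentre.

Step 3
Reactants: 5 [(2,5-dimethylcyclohexa-1,5-dien-1-yl)oxy]trimethylsilane
Product: 6 [(3,6-dimethylbicyclo[4.1.0]hept-2-en-1-yl)oxy]trimethylsilane (racemic)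
Conditions: Et2Zn, CH2I2, Et2O, 0 °C → rt
Reagents that add atoms: diiodomethane, ICI
Why: Furukawa-modified Simmons–Smith cyclopropanation, in which the electrophilic zinc carbenoid selects the more electron-rich, oxygen-bearing double bond of the silyloxy diene; the two ring-fusion stereocentres form as a racemic cis pair that step 4 destroys.

Step 4
Reactants: 6 [(3,6-dimethylbicyclo[4.1.0]hept-2-en-1-yl)oxy]trimethylsilane
Product: 8 3,6-dimethylcyclohepta-2,6-dien-1-one, via β-chloro ketone 7 (not isolated)
Conditions: FeCl3, DMF, 0 °C → rt; then NaOAc, MeOH, 65 °C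
Reagents that add atoms: none
Why: Saegusa-type oxidative ring expansion of a siloxycyclopropane: one-electron oxidation by FeCl3 opens the internal cyclopropane bond to the tertiary β-keto radical, chlorine transfer gives the ring-enlarged β-chloro ketone, and acetate-mediated dehydrochlorination gives the symmetric cross-conjugated dienone, which has no stereocentre.

Step 5
Reactants: 9 ethyl 4-methyl-3-oxopentanoate
Product: 10 ethyl (3R)-3-hydroxy-4-methylpentanoate
Conditions: H2 (50 atm), RuCl2[(S)-BINAP] (0.2 mol%), EtOH, 60 °C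
Reagents that add atoms: none
Why: Noyori asymmetric hydrogenation of a β-keto ester: the ester-chelated ketone is reduced by the (S)-BINAP–ruthenium hydride on the face that gives (S)-3-hydroxybutanoate from acetoacetate, which here is labelled 3R because isopropyl outranks CH2CO2Et.

Step 6
Reactants: 10 ethyl (3R)-3-hydroxy-4-methylpentanoate
Product: 11 ethyl (3R)-4-methyl-3-(triethylsilyloxy)pentanoate
Conditions: Et3SiCl, imidazole, CH2Cl2, 0 °C → rt
Reagents that add atoms: chlorotriethylsilane, CC[Si](Cl)(CC)CC
Why: Imidazole-promoted O-silylation of a secondary alcohol, which does not touch the stereocentre.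

Step 7
Reactants: 11 ethyl (3R)-4-methyl-3-(triethylsilyloxy)pentanoate
Product: 12 (3R)-4-methyl-3-(triethylsilyloxy)pentan-1-ol
Conditions: iBu2AlH, CH2Cl2, −78 → 0 °C; aq. potassium sodium tartrate
Reagents that add atoms: none
Why: Aluminium hydride reduction of the ester to the primary alcohol, under which the silyl ether and the stereocentre are stable.

Step 8
Reactants: 12 (3R)-4-methyl-3-(triethylsilyloxy)pentan-1-ol
Product: 13 {[(3R)-1-bromo-4-methylpentan-3-yl]oxy}triethylsilane
Conditions: CBr4, PPh3, imidazole, CH2Cl2, 0 °C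
Reagents that add atoms: tetrabromomethane, BrC(Br)(Br)Br
Why: Appel bromination of the primary alcohol by SN2 displacement of the oxyphosphonium group, with imidazole buffering to protect the silyl ether.

Step 9
Reactants: 13 {[(3R)-1-bromo-4-methylpentan-3-yl]oxy}triethylsilane; 8 3,6-dimethylcyclohepta-2,6-dien-1-one
Product: 15 (6R)-3,6-dimethyl-6-[(3R)-4-methyl-3-(triethylsilyloxy)pentyl]cyclohept-2-en-1-one, via Grignard reagent 14 (not isolated)
Conditions: Mg, Et2O, 35 °C; then slow addition to 8, Cu(OTf)2 (4 mol%), leucinol-derived 1-mesityl-3-(1-hydroxy-4-methylpentan-2-yl)imidazolinium hexafluorophosphate (antipode giving 6R, 5 mol%), Et2O, −30 → 0 °C; aq. NH4Cl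
Reagents that add atoms: none
Why: Copper-catalysed asymmetric conjugate addition of a Grignard reagent to a β-methyl cycloalkenone with a chelating N-heterocyclic carbene ligand; the chiral copper complex selects the enone face and so sets the quaternary C6 as R, the two β-carbons of the symmetric dienone give the same product, the magnesium dienolate formed after one addition is no longer an acceptor, and any C6 epimer is a diastereomer because the chain is enantiopure.

Step 10
Reactants: 15 (6R)-3,6-dimethyl-6-[(3R)-4-methyl-3-(triethylsilyloxy)pentyl]cyclohept-2-en-1-one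
Product: 18 (6R)-7-diazo-3,6-dimethyl-6-[(3R)-4-methyl-3-(triethylsilyloxy)pentyl]cyclohept-2-en-1-one, via lithium enolate 16 (not isolated), via trifluoroacetyl ketone 17 (not isolated)
Conditions: LiN(SiMe3)2, THF, −78 °C; CF3CO2CH2CF3, −78 °C; then 4-acetamidobenzenesulfonyl azide, Et3N, H2O, MeCN, rt
Reagents that add atoms: 4-acetamidobenzenesulfonyl azide, CC(=O)Nc1ccc(cc1)S(=O)(=O)N=[N+]=[N-]
Why: Detrifluoroacetylative diazo transfer (a Regitz-type transfer made for base-sensitive enones): kinetic enolisation at C7, the only α-carbon that carries hydrogen, C-trifluoroacetylation to activate that position, then diazo transfer with loss of the trifluoroacetyl group to the sulfonamide; no stereocentre is touched.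

Step 11
Reactants: 18 (6R)-7-diazo-3,6-dimethyl-6-[(3R)-4-methyl-3-(triethylsilyloxy)pentyl]cyclohept-2-en-1-one
Product: 19 (3R,3aR,8aR)-6,8a-dimethyl-3-(propan-2-yl)-3-(triethylsilyloxy)-2,3,3a,7,8,8a-hexahydroazulen-4(1H)-one
Conditions: Rh2(OAc)4 (2 mol%), CH2Cl2, 40 °C, 18 added over several hours
Reagents that add atoms: none
Why: Rh2(OAc)4 should convert the diazo ketone into an electrophilic rhodium carbenoid at C7 (the later C3a), whose empty orbital engages the carbinol C–H bond of the side chain in a concerted three-centre transition state that forms C3–C3a and passes the hydrogen to C3a. The closest known reaction is the dirhodium tetracarboxylate-catalysed intramolecular 1,5 C–H insertion of α-diazo ketones into ether-activated tertiary C–H bonds. The five-membered ring (C1, C2, C3, C3a, C8a) is closed by 1,5-insertion and is fused onto the existing seven-membered ring. C3 keeps the configuration of the hydrogenation-derived carbinol because insertion goes with retention, and C3a is set with its hydrogen cis to the C8a methyl because the two-carbon tether on C8a can reach the carbenoid only from its own face; in that arrangement the isopropyl group lies away from the C4 carbonyl. The step needs site selectivity for the carbinol C–H and chemoselectivity over ylide formation, 1,2-shift and dimerisation. That C–H is the only one able to give a five-membered ring and is activated by the silyloxy oxygen, quaternary C6 offers no β-hydrogen, the hindered silyl ether oxygen is a poor ylide donor, and slow addition keeps the diazo concentration low.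

Step 12
Reactants: 19 (3R,3aR,8aR)-6,8a-dimethyl-3-(propan-2-yl)-3-(triethylsilyloxy)-2,3,3a,7,8,8a-hexahydroazulen-4(1H)-one
Product: 20 (3R,3aS,4R,8aR)-6,8a-dimethyl-3-(propan-2-yl)-3-(triethylsilyloxy)-1,2,3,3a,4,7,8,8a-octahydroazulen-4-ol
Conditions: NaBH4, CeCl3·7H2O, MeOH, −78 → −40 °C
Reagents that add atoms: none
Why: Luche reduction (1,2-selective borohydride reduction of an enone): hydride should reach C4 from the convex face, where only the C3a hydrogen flanks the carbonyl, while the concave face is screened by the fully substituted C3 and its silyloxy group, so the new hydroxyl is placed cis to the C3 oxygen (4R); the cold, non-basic medium should leave the epimerisable C3a and the β-silyloxy ketone intact.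

Step 13
Reactants: 21 isovanillic acid (3-hydroxy-4-methoxybenzoic acid)
Product: 23 3-(tert-butyldimethylsilyloxy)-4-methoxybenzoic acid, via bis-silyl derivative 22 (not isolated)
Conditions: tBuMe2SiCl, imidazole, DMF, rt; then AcOH, THF, H2O, rt
Reagents that add atoms: tert-butyl(chloro)dimethylsilane, CC(C)(C)[Si](C)(C)Cl
Why: Silylation of both the phenol and the acid followed by selective hydrolysis of the much more labile silyl ester in mild aqueous acid, which leaves the aryl silyl ether.

Step 14
Reactants: 23 3-(tert-butyldimethylsilyloxy)-4-methoxybenzoic acid; 20 (3R,3aS,4R,8aR)-6,8a-dimethyl-3-(propan-2-yl)-3-(triethylsilyloxy)-1,2,3,3a,4,7,8,8a-octahydroazulen-4-ol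
Product: 25 (3R,3aS,4R,8aR)-6,8a-dimethyl-3-(propan-2-yl)-3-(triethylsilyloxy)-1,2,3,3a,4,7,8,8a-octahydroazulen-4-yl 3-(tert-butyldimethylsilyloxy)-4-methoxybenzoate, via mixed anhydride 24 (not isolated)
Conditions: 2,4,6-Cl3C6H2COCl, Et3N, THF, rt; then 20, DMAP, toluene, rt → 40 °C
Reagents that add atoms: none
Why: Yamaguchi esterification: the aroyl group passes from the mixed anhydride through the acyl-DMAP salt to the hindered secondary allylic hydroxyl, the C4–O bond is not broken so 4R is kept, and both silyl ethers are inert.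

Step 15
Reactants: 25 (3R,3aS,4R,8aR)-6,8a-dimethyl-3-(propan-2-yl)-3-(triethylsilyloxy)-1,2,3,3a,4,7,8,8a-octahydroazulen-4-yl 3-(tert-butyldimethylsilyloxy)-4-methoxybenzoate
Product: 26 (3R,3aS,4R,8aR)-3-hydroxy-6,8a-dimethyl-3-(propan-2-yl)-1,2,3,3a,4,7,8,8a-octahydroazulen-4-yl 3-hydroxy-4-methoxybenzoate
Conditions: Bu4NF, AcOH, THF, 0 °C → rt
Reagents that add atoms: none
Why: Fluoride-induced desilylation of the aryl silyl ether and the tertiary triethylsilyl ether; acetic acid buffering avoids free alkoxide (ester cleavage or acyl shift) and strong acid (ionisation of the allylic ester), and no stereocentre is affected.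

Compound list
1 | 3-methylcyclohex-2-en-1-one | CC1=CC(=O)CCC1 | starting material
2 | lithium 5-methylcyclohexa-1,5-dien-1-olate | [Li]OC1=CCCC(C)=C1 | intermediate
3 | 3,6-dimethylcyclohex-2-en-1-one (racemic) | CC1=CC(=O)C(C)CC1 | intermediate
4 | lithium 2,5-dimethylcyclohexa-1,5-dien-1-olate | [Li]OC1=C(C)CCC(C)=C1 | intermediate
5 | [(2,5-dimethylcyclohexa-1,5-dien-1-yl)oxy]trimethylsilane | C[Si](C)(C)OC1=C(C)CCC(C)=C1 | intermediate
6 | [(3,6-dimethylbicyclo[4.1.0]hept-2-en-1-yl)oxy]trimethylsilane (racemic) | C[Si](C)(C)OC12CC1(C)CCC(C)=C2 | intermediate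
7 | 6-chloro-3,6-dimethylcyclohept-2-en-1-one (racemic) | O=C1C=C(C)CCC(C)(Cl)C1 | intermediate
8 | 3,6-dimethylcyclohepta-2,6-dien-1-one | O=C1C=C(C)CCC(C)=C1 | intermediate
9 | ethyl 4-methyl-3-oxopentanoate | CCOC(=O)CC(=O)C(C)C | starting material
10 | ethyl (3R)-3-hydroxy-4-methylpentanoate | CCOC(=O)C[C@@H](O)C(C)C | intermediate
11 | ethyl (3R)-4-methyl-3-(triethylsilyloxy)pentanoate | CCOC(=O)C[C@@H](O[Si](CC)(CC)CC)C(C)C | intermediate
12 | (3R)-4-methyl-3-(triethylsilyloxy)pentan-1-ol | OCC[C@@H](O[Si](CC)(CC)CC)C(C)C | intermediate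
13 | {[(3R)-1-bromo-4-methylpentan-3-yl]oxy}triethylsilane | BrCC[C@@H](O[Si](CC)(CC)CC)C(C)C | intermediate
14 | [(3R)-4-methyl-3-(triethylsilyloxy)pentyl]magnesium bromide | Br[Mg]CC[C@@H](O[Si](CC)(CC)CC)C(C)C | intermediate
15 | (6R)-3,6-dimethyl-6-[(3R)-4-methyl-3-(triethylsilyloxy)pentyl]cyclohept-2-en-1-one | O=C1C=C(C)CC[C@](C)(CC[C@@H](O[Si](CC)(CC)CC)C(C)C)C1 | intermediate
16 | lithium enolate of 15 (O–Li on C1, C1=C7 double bond) | [Li]OC1=C[C@@](C)(CC[C@@H](O[Si](CC)(CC)CC)C(C)C)CCC(C)=C1 | intermediate
17 | (6R)-3,6-dimethyl-6-[(3R)-4-methyl-3-(triethylsilyloxy)pentyl]-7-(trifluoroacetyl)cyclohept-2-en-1-one (C7 epimers and enol form) | O=C1C=C(C)CC[C@](C)(CC[C@@H](O[Si](CC)(CC)CC)C(C)C)C1C(=O)C(F)(F)F | intermediate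
18 | (6R)-7-diazo-3,6-dimethyl-6-[(3R)-4-methyl-3-(triethylsilyloxy)pentyl]cyclohept-2-en-1-one | O=C1C=C(C)CC[C@](C)(CC[C@@H](O[Si](CC)(CC)CC)C(C)C)C1=[N+]=[N-] | intermediate
19 | (3R,3aR,8aR)-6,8a-dimethyl-3-(propan-2-yl)-3-(triethylsilyloxy)-2,3,3a,7,8,8a-hexahydroazulen-4(1H)-one | O=C2C=C(C)CC[C@]3(C)CC[C@@](O[Si](CC)(CC)CC)(C(C)C)[C@H]23 | intermediate
20 | (3R,3aS,4R,8aR)-6,8a-dimethyl-3-(propan-2-yl)-3-(triethylsilyloxy)-1,2,3,3a,4,7,8,8a-octahydroazulen-4-ol | O[C@@H]2C=C(C)CC[C@]3(C)CC[C@@](O[Si](CC)(CC)CC)(C(C)C)[C@H]23 | intermediate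
21 | isovanillic acid (3-hydroxy-4-methoxybenzoic acid) | COc1ccc(C(=O)O)cc1O | starting material
22 | tert-butyldimethylsilyl 3-(tert-butyldimethylsilyloxy)-4-methoxybenzoate | COc1ccc(C(=O)O[Si](C)(C)C(C)(C)C)cc1O[Si](C)(C)C(C)(C)C | intermediate
23 | 3-(tert-butyldimethylsilyloxy)-4-methoxybenzoic acid | COc1ccc(C(=O)O)cc1O[Si](C)(C)C(C)(C)C | intermediate
24 | 3-(tert-butyldimethylsilyloxy)-4-methoxybenzoic 2,4,6-trichlorobenzoic anhydride | COc1ccc(C(=O)OC(=O)c2c(Cl)cc(Cl)cc2Cl)cc1O[Si](C)(C)C(C)(C)C | intermediate
25 | (3R,3aS,4R,8aR)-6,8a-dimethyl-3-(propan-2-yl)-3-(triethylsilyloxy)-1,2,3,3a,4,7,8,8a-octahydroazulen-4-yl 3-(tert-butyldimethylsilyloxy)-4-methoxybenzoate | COc1ccc(C(=O)O[C@@H]2C=C(C)CC[C@]3(C)CC[C@@](O[Si](CC)(CC)CC)(C(C)C)[C@H]23)cc1O[Si](C)(C)C(C)(C)C | intermediate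
26 | (3R,3aS,4R,8aR)-3-hydroxy-6,8a-dimethyl-3-(propan-2-yl)-1,2,3,3a,4,7,8,8a-octahydroazulen-4-yl 3-hydroxy-4-methoxybenzoate | COc1ccc(C(=O)O[C@@H]2C=C(C)CC[C@]3(C)CC[C@@](O)(C(C)C)[C@H]23)cc1O | target

Total step count: 15.
Longest linear sequence: 10 steps (steps 5–12, 14 and 15 from ethyl 4-methyl-3-oxopentanoate; the branch from 3-methylcyclohex-2-en-1-one through steps 1–4, 9–12, 14 and 15 is equally long).

Steps most likely to fail

Step 11. The carbenoid may be diverted before it inserts: the silyl ether oxygen may attack it to give an oxonium ylide, a methyl group may shift from C6, or the carbenoid may dimerise. Insertion may also be slow at the crowded tertiary C–H. The fallback forms the same C3–C3a bond by an aldol-type closure and sets out from ketone 15. Its lithium enolate 16 (LiN(SiMe3)2, THF, −78 °C) is brominated with N-bromosuccinimide to the α-bromo ketone F1. The secondary silyl ether is removed (pyridinium p-toluenesulfonate, MeOH) to give the bromo alcohol F2, which is oxidised with Dess–Martin periodinane to the bromo diketone F3. SmI2 in THF at −78 °C reduces the C–Br bond, and the trivalent samarium enolate, formed specifically at C7, adds to the chelated side-chain ketone (intramolecular Reformatsky-type aldol). This should give the cis-fused hydroxy enone F4 with the C3 oxygen cis to the C4 carbonyl. Silylation (Et3SiOTf, 2,6-lutidine, CH2Cl2, −78 °C) returns to 19.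

Step 9. Face discrimination at the β-carbon of the dienone may be insufficient, or 1,2-addition of the Grignard reagent may compete. The fallback gives up catalyst control and sets out from bromide 13 and dienone 8. Grignard reagent 14 is added with CuBr·SMe2 (10 mol%) in THF at −40 °C without a chiral ligand, which should give 15 together with its C6 epimer, the ketone F5. The mixture is taken through step 10, where the epimeric lithium enolate F6, the trifluoroacetyl ketone F7 and the diazo ketone F8 accompany 16, 17 and 18. In step 11 any diastereomeric bicyclic ketone F9 is rigid and should be separable from 19 on silica. The route is rejoined at 19.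

Step 12. Hydride may be delivered from the concave face, which would give the C4 epimer. The fallback corrects C4 by inversion and sets out from 19. If the reduction gives mainly the 4S alcohol F10, this alcohol is esterified with acid 23 under Mitsunobu conditions (PPh3, diisopropyl azodicarboxylate, toluene, 0 °C → rt). SN2 displacement with inversion at C4 (the tertiary C6 terminus disfavours SN2′ attack) should give ester 25, where the route is rejoined.

Further compounds
F1 | step 11 | (6R)-7-bromo-3,6-dimethyl-6-[(3R)-4-methyl-3-(triethylsilyloxy)pentyl]cyclohept-2-en-1-one (C7 epimers) | O=C1C=C(C)CC[C@](C)(CC[C@@H](O[Si](CC)(CC)CC)C(C)C)C1Br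
F2 | step 11 | (6R)-7-bromo-6-[(3R)-3-hydroxy-4-methylpentyl]-3,6-dimethylcyclohept-2-en-1-one (C7 epimers) | O=C1C=C(C)CC[C@](C)(CC[C@@H](O)C(C)C)C1Br
F3 | step 11 | (6R)-7-bromo-3,6-dimethyl-6-(4-methyl-3-oxopentyl)cyclohept-2-en-1-one (C7 epimers) | O=C1C=C(C)CC[C@](C)(CCC(=O)C(C)C)C1Br
F4 | step 11 | (3R,3aR,8aR)-3-hydroxy-6,8a-dimethyl-3-(propan-2-yl)-2,3,3a,7,8,8a-hexahydroazulen-4(1H)-one | O=C2C=C(C)CC[C@]3(C)CC[C@@](O)(C(C)C)[C@H]23
F5 | step 9 | (6S)-3,6-dimethyl-6-[(3R)-4-methyl-3-(triethylsilyloxy)pentyl]cyclohept-2-en-1-one | O=C1C=C(C)CC[C@@](C)(CC[C@@H](O[Si](CC)(CC)CC)C(C)C)C1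
F6 | step 9 | lithium enolate of F5 (O–Li on C1, C1=C7 double bond) | [Li]OC1=C[C@](C)(CC[C@@H](O[Si](CC)(CC)CC)C(C)C)CCC(C)=C1
F7 | step 9 | (6S)-3,6-dimethyl-6-[(3R)-4-methyl-3-(triethylsilyloxy)pentyl]-7-(trifluoroacetyl)cyclohept-2-en-1-one (C7 epimers and enol form) | O=C1C=C(C)CC[C@@](C)(CC[C@@H](O[Si](CC)(CC)CC)C(C)C)C1C(=O)C(F)(F)F
F8 | step 9 | (6S)-7-diazo-3,6-dimethyl-6-[(3R)-4-methyl-3-(triethylsilyloxy)pentyl]cyclohept-2-en-1-one | O=C1C=C(C)CC[C@@](C)(CC[C@@H](O[Si](CC)(CC)CC)C(C)C)C1=[N+]=[N-]
F9 | step 9 | (3R,3aS,8aS)-6,8a-dimethyl-3-(propan-2-yl)-3-(triethylsilyloxy)-2,3,3a,7,8,8a-hexahydroazulen-4(1H)-one | O=C2C=C(C)CC[C@@]3(C)CC[C@@](O[Si](CC)(CC)CC)(C(C)C)[C@@H]23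
F10 | step 12 | (3R,3aS,4S,8aR)-6,8a-dimethyl-3-(propan-2-yl)-3-(triethylsilyloxy)-1,2,3,3a,4,7,8,8a-octahydroazulen-4-ol | O[C@H]2C=C(C)CC[C@]3(C)CC[C@@](O[Si](CC)(CC)CC)(C(C)C)[C@H]23
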